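The constants have to come from the earlier runs, so I start from those runs and from what is asked.

| flask | substrate | temperature | remark | time |
|---|---|---|---|---|
| ash | 0.24 M | 80 °C | run made earlier |  |
| elm | 0.38 M | 112 °C | run made earlier |  |
| oak | 0.77 M | 80 °C | run made earlier |  |
| blue | 0.20 M | 85 °C |  | 25 min |
| red | 0.50 M | 130 °C |  | 25 min |
| ochre | 0.50 M | 115 °C |  | 25 min |
| grey | 0.79 M | 100 °C |  | 25 min |
| amber | 0.50 M | 140 °C |  | 25 min |

- ash (time / min: target / %, substrate / %): 10.0: 1.2, 94.2; 20.0: 1.4, 89.9; 25.0: 1.2, 85.7; 40.0: 2.6, 78.7; 50.0: 4.2, 74.6
- elm (time / min: target / %, substrate / %): 2.00: 2.3, 76.2; 4.00: 4.7, 58.3; 6.00: 7.4, 45.7; 8.00: 9.0, 36.9; 12.0: 11.6, 22.7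
- oak (time / min: target / %, substrate / %): 4.00: 0.9, 96.8; 10.0: 0.9, 94.8; 20.0: 2.6, 89.5; 30.0: 1.9, 84.0; 50.0: 3.4, 74.6

(standard deviation of a reading: 0.5 percentage points)



- all flasks from highest to lowest amount of target, in percent of the substrate charged, at 25 min (blue / red / ochre / grey / amber)
- the amount of target, in percent of the substrate charged of the flask you put first, at 25 min
- the amount of target, in percent of the substrate charged of the flask you put last, at 25 min

Ash and oak both keep 74.6% of their substrate at 50.0 min, from charges of 0.24 M and 0.77 M, so I read the loss as first order, with constant 0.00586 /min at 80 °C. Elm's last reading gives 0.124 /min at 112 °C, and I interpolate the logarithm of the constant in temperature. Elm's last reading also gives 15.0%: this is the target share, target held per substrate lost, the overall selectivity.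

My reckoning joins the two ends:

target = target share × substrate lost

blue: constant 0.00944 /min, target 3.15%

grey: constant 0.0394 /min, target 9.40%

Elm's loss carried on to 25 min leaves 4.55%, so ochre, red and amber, all hotter than elm, have lost nearly all their substrate. My reckoning ties them near the target share.

Turn the question round. For ochre to stand above amber, the target share must be lower in the hotter flask, or target must fall once substrate is nearly spent. Elm, at its last reading, still holds 22.7% of its substrate, so it does not reach that stretch. I keep the reckoning and put the hotter flask first, but tentatively: it leaves ochre about 0.25 percentage points below amber, against a scatter of 0.5 points per reading.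

The forecast gives amber > red > ochre > grey > blue, with 22% first and 3.1% last. That top is above my tied level. Its caution: “the plateau could be flat, or target could degrade unseen”.

The simulation gives amber > red > ochre > grey > blue, with amber at 23.5% and blue at 3.08%.

    substrate ⇌ side product (K = 2.30, k = 0.0142 /min, Ea = 120 kJ/mol, ΔH = −38.0 kJ/mol)
    substrate → intermediate A (k = 0.00954 /min, Ea = 109 kJ/mol)
    substrate → target (k = 0.00597 /min, Ea = 108 kJ/mol)
    intermediate A ⇌ intermediate B (K = 0.883, k = 0.0387 /min, Ea = 100 kJ/mol, ΔH = −28.0 kJ/mol)
    substrate ⇌ dormant form (K = 25.1, k = 0.0145 /min, Ea = 106 kJ/mol, ΔH = −5.00 kJ/mol)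
    (constants at 100 °C)

On blue the target share gives 3.15% against 3.08%, and on grey 9.40% against 9.12%. Amber stands 2.5 points above red, and its target is higher than the target share. The neighbour is amber read at 6.0 min, with 3.9% of its substrate left:

target share × substrate lost = 14.4%

That flask holds 19.3% of target, more than this reckoning gives. From there to 25 min, amber's substrate falls by 3.1 points while its target rises by 4.2 points.

The data stem from a simulated flask with constants of no real substance, noise included.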